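Beside an earlier amber flask with 1.10 equiv of free base I set grey at 2.20 equiv and red at 4.40 equiv, and I ask what the extra base buys.

in all of them: solid electrophile 0.50 M; protonated nucleophile 1.30 equiv; time 2.5 d

| charge | free base |
|---|---|
| amber | 1.10 equiv |
| grey | 2.20 equiv |
| red | 4.40 equiv |

    nucleophile + acid set free ⇌ protonated nucleophile, settled at all times (K1 = 15600 M⁻¹)
    solid electrophile ⇌ electrophile, rate k2*(cs2 - [electrophile]) while solid is left; crystals form when [electrophile] > cs2 (cs2 = 0.19 M, k2 = 0.00644 min⁻¹)
    electrophile + nucleophile → acid set free + target (k3 = 0.0491 M⁻¹ min⁻¹)
    electrophile + target → side product (k4 = 0.00108 M⁻¹ min⁻¹)
    acid set free + free base ⇌ salt of the base (K5 = 5700 M⁻¹, k5 = 0.00431 M⁻¹ min⁻¹)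

- part of the solid electrophile that has reacted (what has only dissolved counts as not reacted) at the end, amber
- part of the solid electrophile that has reacted (what has only dissolved counts as not reacted) at the end, grey
- part of the solid electrophile that has reacted (what has only dissolved counts as not reacted) at the end, red
- what raising the equivalents of free base from its lowest to its highest value here does to the part of the solid electrophile that has reacted (what has only dissolved counts as not reacted) (changes below 5 percentage points count as none) (no change / it falls / it rises)

I climb the ladder of times from the fastest rung. The balance between nucleophile and protonated nucleophile is kept at once. Dissolving follows with a half-life of 0.0747 d, far shorter than the run, so while solid is left the electrophile stands near 0.19 M.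

Next, in amber, comes the taking of acid set free by free base, with a half-life of 0.20 d by its forward rate alone at the charged amounts, shorter than the run, so I take the acid as steady within the run (a quasi-steady state). Each coupling of electrophile with nucleophile frees one acid, and replacing that nucleophile from the protonated nucleophile frees a second, so the base must take two acids per coupling. Putting the balance into this gives the square root of half the product of the coupling coefficient, that electrophile, the base's coefficient, the free base and the protonated nucleophile as charged, over the balance constant: 2.15 × 10⁻⁵ M min⁻¹ in amber. This is the pace, the coupling rate that acid-taking allows. It goes with the square root of the base, so red has 4.29 × 10⁻⁵ M min⁻¹.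

Higher up stands the life of target against electrophile, 3.38 d, longer than the run but close to it. The run is 0.739 of that life, so a mean share 0.707 of the target made survives, and each coupling consumes 1.29 electrophile. The top rung, charge over pace, is 16.2 d in amber, longer than the run. I commit to 20.0% for amber, 28.3% for grey and 40.0% for red.

The forecast, lower than mine, gives 19%, 26% and 36%, and for the trend it rises, holding that the nucleophile level “rises roughly with the square root of the base loading”.

The simulation gives 18.9%, 25.5% and 34.9%; for the trend, it rises, by 16 percentage points. The pace ratio carries red to the neighbour with 0.780 equiv of protonated nucleophile: 3.33 × 10⁻⁵ M min⁻¹ gives 27.1%, and that flask reads 26.9%. Red has not come to rest at 2.5 d: electrophile holds 36.3%, solid electrophile 28.8%, and charge over pace is 8.09 d. Read at 10 d, red stands at 99.3%. After 25.0 d, amber reaches 97.9%, grey 100% and red 100%, with red holding target 32.9% and side product 67.1%.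

The constants used here were set for the occasion; the rest is arithmetic.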